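Everything rests on disconnecting the O1–C2 bond of the 2,2-dimethyl-2H-pyran ring, which is the oxa-6π valence isomer of a vinylogous ortho-quinone methide. The key step condenses prenal onto the open dihydrochalcone triphenol and lets the resulting 1-oxatriene electrocyclise, so that the C4–C4a bond and the ring-closing O1–C2 bond form in one operation without protecting groups. It exploits the acylresorcinol ring A: the phenol oxygen on C8a lies para to the ketone, C4a is the only free carbon ortho to it, and C8 is blocked by the prenyl group. The precursor, a 3'-prenyl dihydrochalcone, comes from C-prenylation, Claisen–Schmidt condensation and selective enone hydrogenation.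

Key step: step 4

Remark: the target is achiral; the only stereochemical elements on the route are the E-alkene of 6 and the Z-exocyclic alkene of the transient 9. Chromene numbering (O1, C2, C3, C4, C4a, C5 to C8, C8a) is used for the target, and primed numbering (C1' to C6', C1' bearing the ketone) for ring A of the open precursors.

Step 1
Reactants: 1 2,4-dihydroxyacetophenone; 2 prenyl bromide (1-bromo-3-methylbut-2-ene)
Product: 3 1-[2,4-dihydroxy-3-(3-methylbut-2-en-1-yl)phenyl]ethan-1-one
Conditions: KOH (aq, 10%, 2 equiv), prenyl bromide (1 equiv, slow addition), 0 °C to rt; then HCl (aq, 1 M)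
Reagents that add atoms: prenyl bromide (2), CC(C)=CCBr
Why: C-alkylation of an ambident phenoxide by SN2 on the allylic bromide, in which water hydrogen-bonds the phenoxide oxygens and so disfavours O-alkylation, and the dianion should react at C3, the most electron-rich carbon flanked by both oxygens; no stereocentre is formed.

Step 2
Reactants: 3 1-[2,4-dihydroxy-3-(3-methylbut-2-en-1-yl)phenyl]ethan-1-one; 4 4-hydroxybenzaldehyde
Product: 6 isobavachalcone [(E)-1-[2,4-dihydroxy-3-(3-methylbut-2-en-1-yl)phenyl]-3-(4-hydroxyphenyl)prop-2-en-1-one], via β-hydroxy ketone 5 (not isolated)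
Conditions: KOH (aq, 50%), EtOH, N2, rt to 50 °C; then HCl (aq, 1 M), 0 °C, to pH 5
Reagents that add atoms: 4-hydroxybenzaldehyde (4), O=Cc1ccc(O)cc1
Why: Claisen–Schmidt (crossed aldol) condensation in which the methyl ketone enolate adds to the non-enolisable aldehyde to give 5 and E1cB loss of hydroxide should deliver the conjugated enone as the thermodynamically favoured E-isomer, the prenyl group being inert to base.

Step 3
Reactants: 6 isobavachalcone
Product: 7 1-[2,4-dihydroxy-3-(3-methylbut-2-en-1-yl)phenyl]-3-(4-hydroxyphenyl)propan-1-one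
Conditions: H2 (1 atm), RhCl(PPh3)3 (5 mol%), toluene/EtOH 1:1, rt
Reagents that add atoms: none
Why: Homogeneous catalytic hydrogenation with RhCl(PPh3)3 should reduce the disubstituted conjugated enone C=C much faster than the trisubstituted prenyl alkene and leave the ketone and both arenes untouched, a chemoselectivity established for prenylated chalcones; no stereocentre is formed.

Step 4
Reactants: 7 1-[2,4-dihydroxy-3-(3-methylbut-2-en-1-yl)phenyl]-3-(4-hydroxyphenyl)propan-1-one; 8 prenal (3-methylbut-2-enal)
Product: 10 1-[7-hydroxy-2,2-dimethyl-8-(3-methylbut-2-en-1-yl)-2H-chromen-6-yl]-3-(4-hydroxyphenyl)propan-1-one (the target), via ortho-quinone methide 9 (not isolated)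
Conditions: prenal (3 equiv), ethylenediammonium diacetate (EDDA, 20 mol%), xylene, 140 °C
Reagents that add atoms: prenal (8), CC(C)=CC=O
Why: EDDA turns prenal 8 into an iminium ion that is attacked by C5' of ring A, and loss of the amine from the adduct gives the vinylogous ortho-quinone methide 9, a 1-oxatriene whose thermally allowed disrotatory oxa-6π electrocyclisation forms the O–C(CH3)2 bond and restores the aromaticity of ring A. The closest known reaction type is the amine-mediated formal [3+3] chromene annulation of resorcinols and acylresorcinols with enals (Knoevenagel-type condensation followed by oxa-6π electrocyclisation). The six-membered pyran ring is closed by a 6π electrocyclic (pericyclic) closure onto the dimethyl-substituted diene terminus and not by a polar addition. No stereocentre is created, because the new sp3 carbon C2 carries two methyl groups, and the cis C3=C4 alkene follows from the ring. The step needs regioselectivity on ring A, which the substrate secures because C3' is blocked by the prenyl group and the 2'-OH is para to C5' and hydrogen-bonded to the ketone, so that only the 4'-oxygen can become the quinone methide oxygen. It also needs chemoselectivity over ring B and the ketone α-carbon, which rests on the far higher carbon nucleophilicity of the resorcinol-type ring A compared with a monophenol or an unactivated ketone under these mild conditions.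

Compound list
1 | 2,4-dihydroxyacetophenone | CC(=O)c1ccc(O)cc1O | starting material
2 | prenyl bromide (1-bromo-3-methylbut-2-ene) | CC(C)=CCBr | starting material
3 | 1-[2,4-dihydroxy-3-(3-methylbut-2-en-1-yl)phenyl]ethan-1-one | CC(=O)c1ccc(O)c(CC=C(C)C)c1O | intermediate
4 | 4-hydroxybenzaldehyde | O=Cc1ccc(O)cc1 | starting material
5 | racemic β-hydroxy ketone, 1-[2,4-dihydroxy-3-(3-methylbut-2-en-1-yl)phenyl]-3-hydroxy-3-(4-hydroxyphenyl)propan-1-one | CC(C)=CCc1c(O)ccc(C(=O)CC(O)c2ccc(O)cc2)c1O | intermediate (not isolated)
6 | isobavachalcone, (E)-1-[2,4-dihydroxy-3-(3-methylbut-2-en-1-yl)phenyl]-3-(4-hydroxyphenyl)prop-2-en-1-one | CC(C)=CCc1c(O)ccc(C(=O)/C=C/c2ccc(O)cc2)c1O | intermediate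
7 | 1-[2,4-dihydroxy-3-(3-methylbut-2-en-1-yl)phenyl]-3-(4-hydroxyphenyl)propan-1-one | CC(C)=CCc1c(O)ccc(C(=O)CCc2ccc(O)cc2)c1O | intermediate
8 | prenal (3-methylbut-2-enal) | CC(C)=CC=O | starting material
9 | vinylogous ortho-quinone methide, (6Z)-3-hydroxy-4-[3-(4-hydroxyphenyl)propanoyl]-2-(3-methylbut-2-en-1-yl)-6-(3-methylbut-2-en-1-ylidene)cyclohexa-2,4-dien-1-one | CC(C)=CCC1=C(O)C(C(=O)CCc2ccc(O)cc2)=C/C(=C/C=C(C)C)C1=O | intermediate (not isolated)
10 | 1-[7-hydroxy-2,2-dimethyl-8-(3-methylbut-2-en-1-yl)-2H-chromen-6-yl]-3-(4-hydroxyphenyl)propan-1-one | CC(C)=CCc1c(O)c(C(=O)CCc2ccc(O)cc2)cc2c1OC(C)(C)C=C2 | target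

Total step count: 4
Longest linear sequence: 4 steps (1 → 3 → 6 → 7 → 10)

Steps most likely to fail

Step 4 (key step). The iminium of prenal may oligomerise before the acyl-deactivated ring A attacks it, and condensation may also occur at ring B or stall at the C–C bond-forming stage. The fallback sets out from 7 and replaces the intermolecular C–C bond formation by a sigmatropic one. The most acidic phenol of 7, the 4'-OH para to the ketone, is alkylated with 3-chloro-3-methylbut-1-yne (1 equiv, K2CO3, KI, acetone, reflux) to give the aryl 1,1-dimethylpropargyl ether 1-[2-hydroxy-3-(3-methylbut-2-en-1-yl)-4-[(2-methylbut-3-yn-2-yl)oxy]phenyl]-3-(4-hydroxyphenyl)propan-1-one F1. Heating F1 in N,N-diethylaniline at 140 to 180 °C should trigger the aromatic propargyl Claisen rearrangement to C5' (C3' is blocked) and enolisation. A 1,5-hydrogen shift of the allenyl phenol then leads to the same ortho-quinone methide 9 and, by the same oxa-6π closure, the route comes back at the target 10.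

Step 1. O-alkylation may compete with C-alkylation, attack may occur at C5 in place of C3, and a second prenylation may follow. The fallback sets out from 1 and fixes the regiochemistry by a sigmatropic shift. The 4-OH is alkylated with 3-chloro-3-methylbut-1-yne (K2CO3, KI, acetone, reflux) to give the propargyl ether 1-[2-hydroxy-4-[(2-methylbut-3-yn-2-yl)oxy]phenyl]ethan-1-one F2. Semi-hydrogenation (H2, Pd/CaCO3 poisoned with Pb(OAc)2, quinoline, EtOAc, rt) gives the 1,1-dimethylallyl ether 1-[2-hydroxy-4-[(2-methylbut-3-en-2-yl)oxy]phenyl]ethan-1-one F3. Aromatic Claisen rearrangement of F3 (N,N-diethylaniline, 130 to 180 °C) should deliver the prenyl group to C3, the position favoured by the bond fixation of the chelated ring, and comes back at 3.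

Step 2. The aldol addition may stall because the polyanionic ketone is a poor enolate precursor and the phenoxide aldehyde a poor electrophile. The 2'-hydroxychalcone may also cyclise to the flavanone on acidification, and the electron-rich polyphenolate may be oxidised by air. The fallback sets out from 3 and 4 and masks the acidic phenols. Compound 3 is converted with MOMCl (K2CO3, acetone) into the 4-O-MOM ketone 1-[2-hydroxy-4-(methoxymethoxy)-3-(3-methylbut-2-en-1-yl)phenyl]ethan-1-one F4, the chelated 2-OH staying free. Compound 4 is converted in the same way into 4-(methoxymethoxy)benzaldehyde F5. Condensation of F4 and F5 (KOH, EtOH/H2O, rt) gives the bis-MOM chalcone (E)-1-[2-hydroxy-4-(methoxymethoxy)-3-(3-methylbut-2-en-1-yl)phenyl]-3-[4-(methoxymethoxy)phenyl]prop-2-en-1-one F6. Brief treatment of F6 with HCl (3 M) in MeOH at 50 °C removes both acetals and comes back at 6.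

Further compounds
F1 | step 4 | 1-[2-hydroxy-3-(3-methylbut-2-en-1-yl)-4-[(2-methylbut-3-yn-2-yl)oxy]phenyl]-3-(4-hydroxyphenyl)propan-1-one | CC(C)=CCc1c(OC(C)(C)C#C)ccc(C(=O)CCc2ccc(O)cc2)c1O
F2 | step 1 | 1-[2-hydroxy-4-[(2-methylbut-3-yn-2-yl)oxy]phenyl]ethan-1-one | CC(=O)c1ccc(OC(C)(C)C#C)cc1O
F3 | step 1 | 1-[2-hydroxy-4-[(2-methylbut-3-en-2-yl)oxy]phenyl]ethan-1-one | CC(=O)c1ccc(OC(C)(C)C=C)cc1O
F4 | step 2 | 1-[2-hydroxy-4-(methoxymethoxy)-3-(3-methylbut-2-en-1-yl)phenyl]ethan-1-one | CC(=O)c1ccc(OCOC)c(CC=C(C)C)c1O
F5 | step 2 | 4-(methoxymethoxy)benzaldehyde | COCOc1ccc(C=O)cc1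
F6 | step 2 | (E)-1-[2-hydroxy-4-(methoxymethoxy)-3-(3-methylbut-2-en-1-yl)phenyl]-3-[4-(methoxymethoxy)phenyl]prop-2-en-1-one | CC(C)=CCc1c(OCOC)ccc(C(=O)/C=C/c2ccc(OCOC)cc2)c1O
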